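**Plan**

1. Numbering used throughout: bridgeheads C1 and C5, bridging ketone C9, enolised aroyl bridge C2–C3–C4 (ring B with C1, C5, C9), and C6H2–C7H–C8 (ring A with C1, C5, C9); C1' is the first carbon of the chain on C7.
2. Enabling feature: C6–C7–C8 with the C8 methyl and the C8 chain is a 3-methylalk-2-enyl (geranyl-type) group on C5, and the C7 chain is a second such allyl unit added as an electrophile across its C7=C8 olefin, so ring A can close onto a finished ring B.
3. Retrosynthesis: first the four terminal isopropylidene units (back to vinyl groups) and the aryl O–methyl bond, then C7–C1' and C1–C8 together, then C5–C6, then the two ring–allyl bonds and the aryl–carbonyl bond to phloroglucinol.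
4. Forward: ring B is the phloroglucinol ring (acylated, twice C-allylated, dearomatised by C-alkylation at one allyl-bearing carbon); ring A closes in one cation–olefin step; demethylation and a fourfold cross-metathesis complete the chains.
5. Stereochemistry: C5 comes from a catalyst-controlled choice between the two enantiotopic faces of an allyl-bearing carbon; C1, C7 and C8 are relayed from C5 in the ring closure (face reached by the tether, anti addition across the (E)-olefin, chair with the new chain equatorial); both (E)-olefins come from one syn carbometallation.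

Key step: step 6

Remark: which pseudoenantiomeric ammonium salt (cinchonidine- or cinchonine-derived) gives the (S) quaternary centre in step 5 cannot be predicted safely; it is assumed that one of them does, and that one is used.

**Route**

Step 1
Reactants: 1 phloroglucinol; 2 3-methoxybenzoyl chloride
Product: 3 (3-methoxyphenyl)(2,4,6-trihydroxyphenyl)methanone
Conditions: AlCl3 (4 equiv), PhNO2/CH2Cl2, 0 °C to rt; aq. HCl work-up
Reagents that add atoms: none
Why: Friedel–Crafts acylation of the very electron-rich ring should stop after one C-acylation because the chelated aryl ketone deactivates it; the meta methyl ether, which masks the future phenol through the base- and cation-mediated steps, is not cleaved by AlCl3 at this temperature.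

Step 2
Reactants: 3 (3-methoxyphenyl)(2,4,6-trihydroxyphenyl)methanone; 4 allyl bromide (two equivalents are incorporated)
Product: 5 (3-methoxyphenyl)[2,4,6-trihydroxy-3,5-di(prop-2-en-1-yl)phenyl]methanone
Conditions: allyl bromide (2.1 equiv), aq. KOH (3 equiv), 0 °C; then acidify
Reagents that add atoms: allyl bromide (second equivalent), C=CCBr
Why: Twofold C-allylation of an acylphloroglucinolate in water, where the hydrogen-bonded phenoxide oxygens leave the two free ring carbons as the reactive sites and each takes up one molecule of allyl bromide; mono- and over-allylated by-products should be separable by chromatography.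

Step 3
Reactants: 6 hex-5-en-1-yne
Product: 8 (2E)-3-methylhepta-2,6-dien-1-ol, via alkenyldimethylalane 7 (not isolated)
Conditions: Me3Al (2 equiv), Cp2ZrCl2 (0.2 equiv), CH2Cl2, 0 °C to rt; then (CH2O)n, THF, 0 °C to rt; aq. HCl
Reagents that add atoms: trimethylaluminium, C[Al](C)C; formaldehyde (from paraformaldehyde), C=O
Why: Negishi carboalumination adds methyl and aluminium syn across the terminal alkyne with aluminium at the terminus, while the monosubstituted alkene is far slower under these conditions; hydroxymethylation of the alkenylalane with retention fixes the (E)-olefin.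

Step 4
Reactants: 8 (2E)-3-methylhepta-2,6-dien-1-ol
Product: 9 (2E)-1-bromo-3-methylhepta-2,6-diene
Conditions: PBr3 (0.4 equiv), Et2O, −10 to 0 °C; used promptly
Reagents that add atoms: phosphorus tribromide, BrP(Br)Br
Why: Bromination of a primary allylic alcohol through its phosphite ester at low temperature should proceed without allylic transposition or loss of olefin geometry, as in the standard preparation of geranyl bromide.

Step 5
Reactants: 5 (3-methoxyphenyl)[2,4,6-trihydroxy-3,5-di(prop-2-en-1-yl)phenyl]methanone; 9 (2E)-1-bromo-3-methylhepta-2,6-diene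
Product: 10 (6S)-3,5-dihydroxy-4-(3-methoxybenzoyl)-6-[(2E)-3-methylhepta-2,6-dien-1-yl]-2,6-di(prop-2-en-1-yl)cyclohexa-2,4-dien-1-one (ring carbon 6 is C5 of the plan)
Conditions: N-(9-anthracenylmethyl)-O-allylcinchonidinium or -cinchoninium bromide (0.1 equiv, the pseudoenantiomer that furnishes (S)-10), CsOH·H2O (3 equiv), 9 (1.05 equiv), toluene/CH2Cl2, −50 °C; then aq. citric acid
Reagents that add atoms: none
Why: Alkylative dearomatisation: the phloroglucinolate reacts with the allylic bromide at an allyl-bearing ring carbon, and because the two faces of that carbon are enantiotopic, the chiral ammonium ion pair (asymmetric phase-transfer alkylation) should select one of them and set the C5 quaternary centre as (S).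

Step 6
Reactants: 10 (6S)-3,5-dihydroxy-4-(3-methoxybenzoyl)-6-[(2E)-3-methylhepta-2,6-dien-1-yl]-2,6-di(prop-2-en-1-yl)cyclohexa-2,4-dien-1-one; 9 (2E)-1-bromo-3-methylhepta-2,6-diene
Product: 11 (1S,5S,7R,8S)-8-(but-3-en-1-yl)-4-hydroxy-3-(3-methoxybenzoyl)-8-methyl-7-[(2E)-3-methylhepta-2,6-dien-1-yl]-1,5-di(prop-2-en-1-yl)bicyclo[3.3.1]non-3-ene-2,9-dione
Conditions: AgOTf (1.5 equiv), 2,6-di-tert-butylpyridine (2 equiv), 4 Å molecular sieves, CH2Cl2, −78 to −40 °C, 9 (1.3 equiv) added slowly
Reagents that add atoms: none
Why: Proposed new method: AgOTf ionises allylic bromide 9 to an allyl cation whose unsubstituted terminus adds to C7, the less substituted end of the only trisubstituted olefin of 10, and the tertiary C8 cation so formed is captured at once by the C1 enol carbon held 1,3 to C5 across C9, the hindered pyridine taking up the enol proton as its triflate salt. The closest known reaction types are the acid-triggered cation cyclisation of dearomatised prenylated acylphloroglucinols, where a C8 cation is trapped by C1, and the Lewis-acid-promoted addition of allyl halides to trisubstituted alkenes; their union in one event is what is new. Ring A (C1, C9, C5, C6, C7, C8) closes in a 6-endo mode with respect to the C7=C8 olefin through a chair-like array in which C7 folds away from the C9 carbonyl. C7 and C8 are fixed relative to each other by anti addition of cation and enol across the (E)-olefin, the chair with the incoming chain equatorial places that chain exo and the C8 methyl axial, and C1 follows from C5 because the tether reaches only the enol face that carries C6. The selectivity needed is attack of the cation on C7=C8 in preference to every other π-nucleophile, and it is secured by design: all other olefins of 10 and the far end of 9 are monosubstituted vinyl groups, several orders of magnitude less nucleophilic, the aryl ring is deactivated by its carbonyl group, and the chelated enol oxygens should alkylate only reversibly under these ionising conditions. Direct allylation of C1 and oxygen capture of the C8 cation remain the open risks and are countered by low temperature, slow addition of 9 and a medium that keeps the triketone as its neutral hydrogen-bonded enol.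

Step 7
Reactants: 11 (1S,5S,7R,8S)-8-(but-3-en-1-yl)-4-hydroxy-3-(3-methoxybenzoyl)-8-methyl-7-[(2E)-3-methylhepta-2,6-dien-1-yl]-1,5-di(prop-2-en-1-yl)bicyclo[3.3.1]non-3-ene-2,9-dione
Product: 12 (1S,5S,7R,8S)-8-(but-3-en-1-yl)-4-hydroxy-3-(3-hydroxybenzoyl)-8-methyl-7-[(2E)-3-methylhepta-2,6-dien-1-yl]-1,5-di(prop-2-en-1-yl)bicyclo[3.3.1]non-3-ene-2,9-dione
Conditions: NaSEt (6 equiv), DMF (degassed), 130 °C; aq. HCl work-up
Reagents that add atoms: none
Why: SN2 demethylation of an aryl methyl ether by thiolate; the triketone is shielded as its enolate, isolated olefins do not react with thiolate, and no stereocentre can epimerise (three are quaternary and C7 is not alpha to a carbonyl group).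

Step 8
Reactants: 12 (1S,5S,7R,8S)-8-(but-3-en-1-yl)-4-hydroxy-3-(3-hydroxybenzoyl)-8-methyl-7-[(2E)-3-methylhepta-2,6-dien-1-yl]-1,5-di(prop-2-en-1-yl)bicyclo[3.3.1]non-3-ene-2,9-dione
Product: 13 (1S,5S,7R,8S)-7-[(2E)-3,7-dimethylocta-2,6-dien-1-yl]-4-hydroxy-3-(3-hydroxybenzoyl)-8-methyl-8-(4-methylpent-3-en-1-yl)-1,5-bis(3-methylbut-2-en-1-yl)bicyclo[3.3.1]non-3-ene-2,9-dione (CNP0285073.1)
Conditions: 2-methylbut-2-ene (neat, large excess), second-generation Grubbs catalyst RuCl2(=CHPh)(H2IMes)(PCy3) (0.1 equiv), 40 °C, sealed vessel
Reagents that add atoms: 2-methylbut-2-ene, CC=C(C)C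
Why: Olefin cross-metathesis: each of the four monosubstituted vinyl groups should exchange its CH2 terminus for an isopropylidene unit with loss of propene, as in the usual allyl-to-prenyl conversion on this ring system, while the trisubstituted (E)-olefin of the C7 chain and the new isopropylidene termini react much more slowly.

**Compound list**

1 | phloroglucinol | Oc1cc(O)cc(O)c1 | starting material
2 | 3-methoxybenzoyl chloride | COc1cccc(c1)C(Cl)=O | starting material
3 | (3-methoxyphenyl)(2,4,6-trihydroxyphenyl)methanone | COc1cccc(c1)C(=O)c1c(O)cc(O)cc1O | intermediate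
4 | allyl bromide | C=CCBr | starting material
5 | (3-methoxyphenyl)[2,4,6-trihydroxy-3,5-di(prop-2-en-1-yl)phenyl]methanone | COc1cccc(c1)C(=O)c1c(O)c(CC=C)c(O)c(CC=C)c1O | intermediate
6 | hex-5-en-1-yne | C#CCCC=C | starting material
7 | dimethyl[(1E)-2-methylhexa-1,5-dien-1-yl]alane | C=CCC/C(C)=C/[Al](C)C | intermediate (not isolated)
8 | (2E)-3-methylhepta-2,6-dien-1-ol | C=CCC/C(C)=C/CO | intermediate
9 | (2E)-1-bromo-3-methylhepta-2,6-diene | C=CCC/C(C)=C/CBr | intermediate
10 | (6S)-3,5-dihydroxy-4-(3-methoxybenzoyl)-6-[(2E)-3-methylhepta-2,6-dien-1-yl]-2,6-di(prop-2-en-1-yl)cyclohexa-2,4-dien-1-one | C=CCC/C(C)=C/C[C@]1(CC=C)C(=O)C(CC=C)=C(O)C(C(=O)c2cccc(OC)c2)=C1O | intermediate (key-step precursor)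
11 | (1S,5S,7R,8S)-8-(but-3-en-1-yl)-4-hydroxy-3-(3-methoxybenzoyl)-8-methyl-7-[(2E)-3-methylhepta-2,6-dien-1-yl]-1,5-di(prop-2-en-1-yl)bicyclo[3.3.1]non-3-ene-2,9-dione | C=CCC/C(C)=C/C[C@@H]1C[C@]2(CC=C)C(=O)[C@@](CC=C)(C(=O)C(C(=O)c3cccc(OC)c3)=C2O)[C@@]1(C)CCC=C | intermediate (key-step product)
12 | (1S,5S,7R,8S)-8-(but-3-en-1-yl)-4-hydroxy-3-(3-hydroxybenzoyl)-8-methyl-7-[(2E)-3-methylhepta-2,6-dien-1-yl]-1,5-di(prop-2-en-1-yl)bicyclo[3.3.1]non-3-ene-2,9-dione | C=CCC/C(C)=C/C[C@@H]1C[C@]2(CC=C)C(=O)[C@@](CC=C)(C(=O)C(C(=O)c3cccc(O)c3)=C2O)[C@@]1(C)CCC=C | intermediate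
13 | (1S,5S,7R,8S)-7-[(2E)-3,7-dimethylocta-2,6-dien-1-yl]-4-hydroxy-3-(3-hydroxybenzoyl)-8-methyl-8-(4-methylpent-3-en-1-yl)-1,5-bis(3-methylbut-2-en-1-yl)bicyclo[3.3.1]non-3-ene-2,9-dione | CC(C)=CCC/C(C)=C/C[C@@H]1C[C@]2(CC=C(C)C)C(=O)[C@@](CC=C(C)C)(C(=O)C(C(=O)c3cccc(O)c3)=C2O)[C@@]1(C)CCC=C(C)C | target

**Step count and risks**

Total steps: 8. Longest linear sequence: 6 (steps 1, 2, 5, 6, 7, 8 from phloroglucinol; the bromide branch, steps 3 and 4, also reaches the target in six steps).

Most likely to fail, step 6 (the new method). The cation may allylate C1 or an enol oxygen directly, the C8 cation may be captured by oxygen to give a pyran, or the ring may close through a boat. The fallback makes the same two bonds in two known operations, setting out from 10 and rejoining at 11. Iodonium-induced carbocyclisation of 10 (I2, KI, KHCO3, THF/H2O, 0 °C) should close ring A by anti addition and give the 7-exo-iodide F1 with the C1–C8 bond in place. It is selective because iodonium formation is reversible and only the C7=C8 iodonium has the C1 enolate carbon within reach. Alcohol 8 is converted with ClCO2Me and pyridine into the methyl carbonate F2. A nickel-catalysed reductive cross-electrophile allylation of the secondary iodide (NiCl2(DME), 4,4'-di-tert-butyl-2,2'-bipyridine, zinc powder, MgCl2, DMA, rt) should then join C7 to C1' at the unsubstituted allyl terminus with the (E)-olefin kept. The C7 radical on the way is expected to be trapped on the open exo face, giving 11.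

Second, step 5. Discrimination between the two enantiotopic faces of an allyl-bearing carbon may be poor, or the loosely paired phenoxide may alkylate on oxygen. The fallback sets out from 5 and 9 and rejoins at 10. Alkylation with LiN(SiMe3)2 (3 equiv) in THF at 0 °C, where lithium chelation steers the bromide to carbon, should give the racemic dienone F3. Preparative chromatography on a chiral stationary phase then delivers the (S)-enantiomer 10 and sets aside the (R)-enantiomer F4.

Third, step 8. Ring-closing metathesis between the C1 allyl group and the neighbouring C8 butenyl group (a cycloheptene) may outrun cross-metathesis; ring-opening in neat 2-methylbut-2-ene might return part of it, but this is uncertain. The fallback removes the fast ring-closing partner by carrying the C8 chain with its natural isopropylidene end, setting out from 5 and rejoining at 13. Compound 5 is alkylated under the step 5 conditions with purchased geranyl bromide (CC(C)=CCC/C(C)=C/CBr) to give the geranyl dienone F5. The step 6 conditions with 9 should give the bicycle F6, and NaSEt in DMF the phenol F7. Cross-metathesis of its three remaining vinyl groups then gives 13. The price is that the remote olefin of the C5 chain is no longer masked during the ring closure.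

Further compounds
F1 | step 6 | (1S,5S,7R,8R)-8-(but-3-en-1-yl)-4-hydroxy-7-iodo-3-(3-methoxybenzoyl)-8-methyl-1,5-di(prop-2-en-1-yl)bicyclo[3.3.1]non-3-ene-2,9-dione (iodide exo, equatorial) | I[C@@H]1C[C@]2(CC=C)C(=O)[C@@](CC=C)(C(=O)C(C(=O)c3cccc(OC)c3)=C2O)[C@@]1(C)CCC=C
F2 | step 6 | methyl (2E)-3-methylhepta-2,6-dien-1-yl carbonate | C=CCC/C(C)=C/COC(=O)OC
F3 | step 5 | racemic 3,5-dihydroxy-4-(3-methoxybenzoyl)-6-[(2E)-3-methylhepta-2,6-dien-1-yl]-2,6-di(prop-2-en-1-yl)cyclohexa-2,4-dien-1-one | C=CCC/C(C)=C/CC1(CC=C)C(=O)C(CC=C)=C(O)C(C(=O)c2cccc(OC)c2)=C1O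
F4 | step 5 | (6R)-3,5-dihydroxy-4-(3-methoxybenzoyl)-6-[(2E)-3-methylhepta-2,6-dien-1-yl]-2,6-di(prop-2-en-1-yl)cyclohexa-2,4-dien-1-one | C=CCC/C(C)=C/C[C@@]1(CC=C)C(=O)C(CC=C)=C(O)C(C(=O)c2cccc(OC)c2)=C1O
F5 | step 8 | (6S)-6-[(2E)-3,7-dimethylocta-2,6-dien-1-yl]-3,5-dihydroxy-4-(3-methoxybenzoyl)-2,6-di(prop-2-en-1-yl)cyclohexa-2,4-dien-1-one | CC(C)=CCC/C(C)=C/C[C@]1(CC=C)C(=O)C(CC=C)=C(O)C(C(=O)c2cccc(OC)c2)=C1O
F6 | step 8 | (1S,5S,7R,8S)-4-hydroxy-3-(3-methoxybenzoyl)-8-methyl-7-[(2E)-3-methylhepta-2,6-dien-1-yl]-8-(4-methylpent-3-en-1-yl)-1,5-di(prop-2-en-1-yl)bicyclo[3.3.1]non-3-ene-2,9-dione | C=CCC/C(C)=C/C[C@@H]1C[C@]2(CC=C)C(=O)[C@@](CC=C)(C(=O)C(C(=O)c3cccc(OC)c3)=C2O)[C@@]1(C)CCC=C(C)C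
F7 | step 8 | (1S,5S,7R,8S)-4-hydroxy-3-(3-hydroxybenzoyl)-8-methyl-7-[(2E)-3-methylhepta-2,6-dien-1-yl]-8-(4-methylpent-3-en-1-yl)-1,5-di(prop-2-en-1-yl)bicyclo[3.3.1]non-3-ene-2,9-dione | C=CCC/C(C)=C/C[C@@H]1C[C@]2(CC=C)C(=O)[C@@](CC=C)(C(=O)C(C(=O)c3cccc(O)c3)=C2O)[C@@]1(C)CCC=C(C)C
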